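**Keep ratio.** Start from a ratio: target formed over charge that is neither target nor starting material. Call it the keep ratio, a selectivity factor, and treat a value of 1 as the zero of the scale, where the two shares are equal.

| flask | starting material | precatalyst | remark | time |
|---|---|---|---|---|
| midnight | 6 mM | 3.3 µM | run made earlier |  |
| spring | 6 mM | 1.1 µM | run made earlier |  |
| north | 6.0 mM | 2.2 µM |  | 3.0 h |
| south-east | 12 mM | 2.2 µM |  | 3.0 h |
| north-east | 20 mM | 2.2 µM |  | 3.0 h |
| south-west | 40 mM | 2.2 µM |  | 3.0 h |

| run | time / min | target / % | starting material / % |
|---|---|---|---|
| midnight | 3.00 | 0.7 | 100.0 |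
| midnight | 10.0 | 1.1 | 98.7 |
| midnight | 20.0 | 5.7 | 93.6 |
| midnight | 25.0 | 9.1 | 90.1 |
| midnight | 40.0 | 21.5 | 76.7 |
| midnight | 50.0 | 32.5 | 64.9 |
| midnight | 60.0 | 44.3 | 52.9 |
| spring | 10.0 | 0.5 | 99.7 |
| spring | 20.0 | 1.9 | 98.0 |
| spring | 25.0 | 3.0 | 96.9 |
| spring | 40.0 | 8.1 | 92.1 |
| spring | 50.0 | 11.7 | 87.7 |
| spring | 60.0 | 16.0 | 82.2 |

(standard deviation of a reading: 0.3 percentage points)

- [target] at the end for north, south-east, north-east, south-west, in this order
- how that number moves from the first to the last of them (hardly changes / rises, then falls / rises all the way / falls all the way / falls, then rises)

- the numbers in the tables scatter by 0.3 percentage points (one standard deviation)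
- "hardly changes" means that all values lie within two and a half points (for a concentration: within two and a half percent of the largest)

**Reading it.** Take the last row of each run. The midnight run reads 15.8 and the spring run 8.89, so the run with more precatalyst keeps more. The gaps in the balance behind these ratios, 2.8 percentage points and 1.8 points, are larger than the scatter of 0.3 points, but they stand in the denominator, so treat both ratios as rough readings. Use their mean, 12.4, for the four flasks, whose precatalyst charge lies midway.

**Upper bound.** Work on south-west, the largest charge. With no loss, target would be the whole charge. Now assume the loss is a meeting of two molecules of the charge, so that the keep ratio falls in proportion to the charge. South-west then has 1.85, still above the zero of the scale. Even at complete conversion, target reaches 65.0% of the charge.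

**Lower bound.** Suppose instead that the catalysed rate does not grow with the charge, so that south-west makes as much target as a complete north. That gives 13.9% of the south-west charge. My bracket is wide, and it does not settle the shape of the row.

**The forecast.** It gives 5.2 mM, 10.5 mM, 17 mM and 30 mM, so rises all the way, on the ground “I assume about 10% is lost overall”. Its south-west value is 75.0% of the charge, above my upper bound.

**The flasks.** They give 5.41 mM, 9.68 mM, 13.3 mM and 10.2 mM, so the row rises, then falls, turning at 25 mM. South-west holds 25.5% target, inside the bracket.

    starting material + enzyme → target + enzyme, rate k1*[starting material]*[enzyme]/(1 + ([starting material]/Km1) + ([starting material]/Ksi1)^2) (8.47 mM, 13.7 mM, k = 2.38 × 10⁶ /M/h)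
    starting material → decomposition product (k = 4.23 × 10⁻⁴ /h)
    precatalyst → enzyme (k = 0.279 /h)
    starting material + target → side product (k = 21.7 /M/h)

**Two ratios.** In north after 1.27 h, starting material goes to target 19 times as fast as to side product, and the end ratio of target to side product is 10.4, against the keep ratio of 12.4 read from the runs. South-west was assigned 1.85, but after 3.00 h it holds a ratio of 0.817, with 31.2% side product and 43% starting material left.

The readings are calculated for an exercise; the scatter is artificial.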